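## Retrosynthetic overview

1. **Feature:** number the oxolane O1, C2 (4-hydroxyphenyl), C3 (2,4-dihydroxybenzoyl), C4 (4-hydroxybenzyl), C5 (2,4-dihydroxyphenyl). C3 and C4 each lie β to an arene with OH para to the side chain, the C3–C4 bond joins these two β carbons, and O1 spans the benzylic carbons C2 and C5. This pattern results when two phenoxyl radicals join side chain to side chain (8–8′) and the resulting bis(quinone methide) takes up one water.
2. **End game:** six O-benzyl groups come off last. The C3 aryl ketone is cut between carbonyl and arene into a C3 thioester and 2,4-bis(benzyloxy)phenylboronic acid, and the thioester comes from a C3 N-acyl oxazolidinone.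
3. **Key disconnection:** C3–C4, O1–C2 and O1–C5 are cut in one operation. This gives the p-coumaroyl imide of (S)-4-benzyloxazolidin-2-one, an (E)-1,3-diarylpropene with one free para phenol, and water. The oxolane is the only ring made in the route, and all four stereocentres (2,3-trans, 3,4-trans, 4,5-cis) arise here.
4. **Precursors:** the imide comes from p-coumaric acid in three steps. The diarylpropene comes from 2,4-dihydroxybenzaldehyde and tyrosol by Julia–Kocienski olefination in seven steps.

Key step: step 11

Assumption: the sense of induction at C3 is derived from the Mg-chelated, s-cis rotamer of the imide; if experiment shows the opposite sense, the (R)-enantiomer of the auxiliary is used and nothing else in the route changes.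

## Route

Step 1
Reactants: 1 p-coumaric acid
Product: 3 (E)-3-[4-(tert-butyldimethylsilyloxy)phenyl]acrylic acid, via silyl ester 2 (not isolated)
Conditions: TBSCl (2.3 equiv), imidazole, DMF, rt; then AcOH–THF–H2O, rt
Reagents that add atoms: tert-butyldimethylsilyl chloride, CC(C)(C)[Si](C)(C)Cl
Why: Silyl protection followed by selective solvolysis, in which both acidic OH groups are silylated and the silyl ester, far more labile than the aryl silyl ether, is hydrolysed by aqueous acetic acid, so that only the phenol stays masked for the acylation.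

Step 2
Reactants: 3 (E)-3-[4-(tert-butyldimethylsilyloxy)phenyl]acrylic acid; 4 (S)-4-benzyloxazolidin-2-one
Product: 6 (S)-4-benzyl-3-{(E)-3-[4-(tert-butyldimethylsilyloxy)phenyl]acryloyl}oxazolidin-2-one, via mixed pivalic anhydride 5 (not isolated)
Conditions: PivCl, Et3N, THF, −20 °C; then LiCl, 4, −20 °C to rt
Reagents that add atoms: pivaloyl chloride, CC(C)(C)C(=O)Cl (its acyl group is kept only in 5)
Why: N-Acylation of an oxazolidinone through a mixed anhydride (Et3N/LiCl variant), in which the nitrogen attacks the unhindered cinnamoyl carbonyl of 5 and not the pivaloyl one, and neither the (E)-alkene nor the stereocentre of 4 is touched.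

Step 3
Reactants: 6 silylated imide
Product: 7 (S)-4-benzyl-3-[(E)-3-(4-hydroxyphenyl)acryloyl]oxazolidin-2-one
Conditions: Bu4NF, AcOH (1:1), THF, 0 °C
Reagents that add atoms: none
Why: Fluoride desilylation buffered by acetic acid cleaves the aryl silyl ether at 0 °C, while the absence of free alkoxide or hydroxide keeps the imide intact.

Step 4
Reactants: 8 2-(4-hydroxyphenyl)ethanol (tyrosol)
Product: 9 2-[4-(benzyloxy)phenyl]ethanol
Conditions: BnBr, K2CO3, acetone, reflux
Reagents that add atoms: benzyl bromide, BrCc1ccccc1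
Why: Williamson ether synthesis in which K2CO3 deprotonates only the phenol and not the primary alcohol, so that benzylation is selective for the aryl oxygen.

Step 5
Reactants: 9 2-[4-(benzyloxy)phenyl]ethanol
Product: 10 5-({2-[4-(benzyloxy)phenyl]ethyl}sulfanyl)-1-phenyl-1H-tetrazole
Conditions: 1-phenyl-1H-tetrazole-5-thiol, PPh3, DIAD, THF, 0 °C to rt
Reagents that add atoms: 1-phenyl-1H-tetrazole-5-thiol, Sc1nnnn1-c1ccccc1
Why: Mitsunobu thioetherification, in which the acidic tetrazole thiol displaces the activated primary alcohol by SN2 under neutral conditions.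

Step 6
Reactants: 10 tetrazolyl sulfide
Product: 11 5-({2-[4-(benzyloxy)phenyl]ethyl}sulfonyl)-1-phenyl-1H-tetrazole
Conditions: 30% H2O2, (NH4)6Mo7O24·4H2O (10 mol %), EtOH, 0 °C to rt
Reagents that add atoms: hydrogen peroxide, OO
Why: Molybdate-catalysed peroxide oxidation of a sulfide to the sulfone, which leaves the benzyl ether and the tetrazole unchanged.

Step 7
Reactants: 12 2,4-dihydroxybenzaldehyde
Product: 13 4-(allyloxy)-2-hydroxybenzaldehyde
Conditions: allyl bromide (1.05 equiv), K2CO3 (1.0 equiv), acetone, 50 °C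
Reagents that add atoms: allyl bromide, C=CCBr
Why: Regioselective Williamson ether synthesis, since the 4-OH is free and the more acidic one whereas the 2-OH is tied up in a hydrogen bond to the aldehyde, and allyl is chosen because it can later be removed without acid, strong base or hydrogen.

Step 8
Reactants: 13 4-(allyloxy)-2-hydroxybenzaldehyde
Product: 14 4-(allyloxy)-2-(benzyloxy)benzaldehyde
Conditions: BnBr, K2CO3, DMF, rt to 50 °C
Reagents that add atoms: benzyl bromide, BrCc1ccccc1
Why: Williamson ether synthesis on the remaining hydrogen-bonded phenol in a dipolar aprotic solvent, with benzyl rather than silyl placed ortho to the aldehyde because a silyl group there could migrate to the alkoxide formed in the next step.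

Step 9
Reactants: 11 tetrazolyl sulfone (1.2 equiv); 14 4-(allyloxy)-2-(benzyloxy)benzaldehyde
Product: 16 4-(allyloxy)-2-(benzyloxy)-1-{(E)-3-[4-(benzyloxy)phenyl]prop-1-en-1-yl}benzene, via potassium sulfonyl carbanion 15 (not isolated)
Conditions: KN(SiMe3)2 (1.1 equiv), DME, −78 °C; then 14 (1.0 equiv), −78 °C to rt
Reagents that add atoms: potassium bis(trimethylsilyl)amide, C[Si](C)(C)[N-][Si](C)(C)C.[K+] (potassium is kept only in 15)
Why: Julia–Kocienski olefination, in which addition of the metalated phenyltetrazolyl sulfone to the aromatic aldehyde, Smiles rearrangement and anti elimination should give the (E)-alkene, and keeping the base below the amount of sulfone avoids deprotonation of the doubly activated CH2 of 16 and hence migration of the double bond.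

Step 10
Reactants: 16 allyl ether
Product: 17 (E)-3-(benzyloxy)-4-{3-[4-(benzyloxy)phenyl]prop-1-en-1-yl}phenol
Conditions: Pd(PPh3)4 (5 mol %), morpholine, THF, rt
Reagents that add atoms: none
Why: Tsuji–Trost-type deallylation, in which zerovalent palladium ionises only the allyl aryl ether and morpholine captures the allyl fragment, so that the benzyl ethers and the (E)-alkene in its position are kept and only the phenol para to the propenyl chain is set free.

Step 11
Reactants: 7 p-coumaroyl imide (3 equiv); 17 (E)-propenylresorcinol monophenol (1 equiv)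
Product: 20 (4S)-4-benzyl-3-{[(2S,3S,4S,5R)-5-[2-(benzyloxy)-4-hydroxyphenyl]-4-[4-(benzyloxy)benzyl]-2-(4-hydroxyphenyl)oxolan-3-yl]carbonyl}oxazolidin-2-one, via bis(quinone methide) 18 (not isolated), via C5-hydroxy quinone methide 19 (not isolated)
Conditions: Ag2O (2.5 equiv, in portions), Mg(ClO4)2 (3 equiv), H2O (5 equiv), CH2Cl2–acetone 4:1, rt, dark, 17 added over 10 h; filtration, chromatography on Et3N-deactivated silica
Reagents that add atoms: water, O
Why: Proposed new method: Ag2O removes one electron and one proton from each phenol, the radical from 7 carries spin on the carbon next to the imide carbonyl (electron-poor, future C3) and the radical from 17 on the alkyl-substituted side-chain carbon (electron-rich, future C4), and their combination forms C3–C4 and gives bis(quinone methide) 18. The closest known reaction types are the oxidative 8–8′ dimerisation of (E)-propenylphenols to 2,5-diaryloxolanes with uptake of water and the auxiliary-directed Ag2O dimerisation of hydroxycinnamoyl amides and imides; a selective crossing of two different phenols in this mode has not been shown. Water adds to the methide carbon C5 of 18 (O1–C5, giving 19) and the new hydroxyl closes the only ring by 5-exo-trig conjugate addition to the methide carbon C2 (O1–C2), which restores both arenes. C3 is controlled by the auxiliary, because Mg(ClO4)2 (no oxidisable or silver-binding anion, and a hydroxide too soluble to be precipitated by Ag2O) holds the two imide carbonyls syn and the enoyl unit s-cis, so that the 4-benzyl group covers one face of C3 and bonding on the open face corresponds to 3S, and C4 is controlled by the stacked approach of the two (E)-configured radicals with each hydrogen in the most crowded position about the forming bond, which gives the threo (3,4-trans) relation. C5 and C2 have to be set kinetically, since equilibration through the quinone methides would drain to the all-trans isomer: with H4 in the methide plane (allylic 1,3-strain) external water attacks C5 anti to the large C3 branch, which after closure means 4,5-cis, and the tethered hydroxyl reaches C2 on the face that carries C4 with H3 in the plane, which means 2,3-trans. The step needs crossing over self-coupling (7 and oxidant in excess, 17 fed slowly, so that a radical from 17 meets mostly radicals from 7), side-chain to side-chain bonding over bonding at a ring carbon or at oxygen (only this pairing joins the electron-poor and the electron-rich spin-bearing carbon), and hydration of C5 before C2 (C2 is screened on both faces by the imide and the C4 branch, whereas C5 has the CH2Ar face open and its methide, made more basic by the 2-benzyloxy donor, is activated first by Mg-bound water and by the acidic phenol 7), and because every stereoisomer still carries the auxiliary all are diastereomers and chromatography should give 20 in a single enantiomeric series.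

Step 12
Reactants: 20 oxolane imide diphenol
Product: 21 (4S)-4-benzyl-3-{[(2S,3S,4S,5R)-4-[4-(benzyloxy)benzyl]-2-[4-(benzyloxy)phenyl]-5-[2,4-bis(benzyloxy)phenyl]oxolan-3-yl]carbonyl}oxazolidin-2-one
Conditions: BnBr (2.5 equiv), K2CO3, acetone, 40 °C
Reagents that add atoms: benzyl bromide, BrCc1ccccc1
Why: Williamson ether synthesis in which K2CO3 deprotonates only the two phenols, the phenoxides do not expel the ring alkoxide at this temperature, and capping the para oxygens closes the quinone methide path by which C2 and C5 could later epimerise.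

Step 13
Reactants: 21 tetrabenzyl imide
Product: 22 S-ethyl (2S,3S,4S,5R)-4-[4-(benzyloxy)benzyl]-2-[4-(benzyloxy)phenyl]-5-[2,4-bis(benzyloxy)phenyl]oxolane-3-carbothioate
Conditions: EtSH (3 equiv), n-BuLi (2 equiv), THF, 0 °C
Reagents that add atoms: ethanethiol, CCS
Why: Thiolysis (transacylation) of an N-acyl oxazolidinone by a lithium thiolate, a soft and weakly basic nucleophile that attacks the exocyclic carbonyl without enolising C3 or provoking β-elimination of O1, while C3 already sits trans to both neighbours in its more stable arrangement and 4 is recovered.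

Step 14
Reactants: 23 4-bromoresorcinol
Product: 24 2,4-bis(benzyloxy)-1-bromobenzene
Conditions: BnBr (2.2 equiv), K2CO3, DMF, 60 °C
Reagents that add atoms: benzyl bromide, BrCc1ccccc1
Why: Double Williamson ether synthesis on an unhindered resorcinol, with the aryl bromide inert under these conditions.

Step 15
Reactants: 24 2,4-bis(benzyloxy)-1-bromobenzene
Product: 27 [2,4-bis(benzyloxy)phenyl]boronic acid, via aryllithium 25 (not isolated), via lithium triisopropoxyborate 26 (not isolated)
Conditions: n-BuLi, THF, −78 °C; B(Oi-Pr)3, −78 °C to rt; 1 M HCl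
Reagents that add atoms: triisopropyl borate, CC(C)OB(OC(C)C)OC(C)C; water, O; n-butyllithium, [Li]CCCC (lithium is kept only in 25 and 26)
Why: Bromine–lithium exchange, borylation and hydrolysis, the exchange at −78 °C being much faster than deprotonation of the benzylic ether CH2 groups.

Step 16
Reactants: 22 thioester; 27 [2,4-bis(benzyloxy)phenyl]boronic acid (2 equiv)
Product: 28 [2,4-bis(benzyloxy)phenyl]{(2S,3S,4S,5R)-4-[4-(benzyloxy)benzyl]-2-[4-(benzyloxy)phenyl]-5-[2,4-bis(benzyloxy)phenyl]oxolan-3-yl}methanone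
Conditions: Pd2(dba)3 (2.5 mol %), P(2-furyl)3 (15 mol %), Cu(O2CC4H3S) (copper thiophene-2-carboxylate, 2 equiv), THF, 50 °C
Reagents that add atoms: none
Why: Liebeskind–Srogl ketone synthesis, in which zerovalent palladium inserts into the acyl–sulfur bond and the copper carboxylate binds the thiolate and activates the boronic acid for transmetalation without added base, so that neither enolisation at C3 nor β-elimination of O1 is provoked.

Step 17
Reactants: 28 hexabenzyl ketone
Product: 29 (2,4-dihydroxyphenyl)[(2S,3S,4S,5R)-5-(2,4-dihydroxyphenyl)-4-(4-hydroxybenzyl)-2-(4-hydroxyphenyl)oxolan-3-yl]methanone (target)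
Conditions: H2 (1 atm), Pd(OH)2/C, THF–EtOAc, rt, stopped at full conversion
Reagents that add atoms: none
Why: Catalytic hydrogenolysis, in which aryl benzyl ethers are cleaved much faster than the secondary ring bonds C2–O1 and C5–O1 (the selectivity relied upon in debenzylations of 2-arylchromans and 2,5-diaryloxolane lignans), the hydrogen-bonded 2-hydroxyaryl ketone resists reduction, and the neutral aprotic medium leaves C3 and C5 untouched.

## Compound list

1 | p-coumaric acid | O=C(O)/C=C/c1ccc(O)cc1 | starting material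
2 | tert-butyldimethylsilyl (E)-3-[4-(tert-butyldimethylsilyloxy)phenyl]acrylate | CC(C)(C)[Si](C)(C)OC(=O)/C=C/c1ccc(O[Si](C)(C)C(C)(C)C)cc1 | intermediate
3 | (E)-3-[4-(tert-butyldimethylsilyloxy)phenyl]acrylic acid | O=C(O)/C=C/c1ccc(O[Si](C)(C)C(C)(C)C)cc1 | intermediate
4 | (S)-4-benzyloxazolidin-2-one | O=C1N[C@@H](Cc2ccccc2)CO1 | starting material
5 | (E)-3-[4-(tert-butyldimethylsilyloxy)phenyl]acrylic pivalic anhydride | CC(C)(C)C(=O)OC(=O)/C=C/c1ccc(O[Si](C)(C)C(C)(C)C)cc1 | intermediate
6 | (S)-4-benzyl-3-{(E)-3-[4-(tert-butyldimethylsilyloxy)phenyl]acryloyl}oxazolidin-2-one | O=C(/C=C/c1ccc(O[Si](C)(C)C(C)(C)C)cc1)N1[C@@H](Cc2ccccc2)COC1=O | intermediate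
7 | (S)-4-benzyl-3-[(E)-3-(4-hydroxyphenyl)acryloyl]oxazolidin-2-one | O=C(/C=C/c1ccc(O)cc1)N1[C@@H](Cc2ccccc2)COC1=O | intermediate
8 | 2-(4-hydroxyphenyl)ethanol (tyrosol) | OCCc1ccc(O)cc1 | starting material
9 | 2-[4-(benzyloxy)phenyl]ethanol | OCCc1ccc(OCc2ccccc2)cc1 | intermediate
10 | 5-({2-[4-(benzyloxy)phenyl]ethyl}sulfanyl)-1-phenyl-1H-tetrazole | C(Cc1ccc(OCc2ccccc2)cc1)Sc1nnnn1-c1ccccc1 | intermediate
11 | 5-({2-[4-(benzyloxy)phenyl]ethyl}sulfonyl)-1-phenyl-1H-tetrazole | O=S(=O)(CCc1ccc(OCc2ccccc2)cc1)c1nnnn1-c1ccccc1 | intermediate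
12 | 2,4-dihydroxybenzaldehyde | O=Cc1ccc(O)cc1O | starting material
13 | 4-(allyloxy)-2-hydroxybenzaldehyde | O=Cc1ccc(OCC=C)cc1O | intermediate
14 | 4-(allyloxy)-2-(benzyloxy)benzaldehyde | O=Cc1ccc(OCC=C)cc1OCc1ccccc1 | intermediate
15 | potassium salt of sulfone 11, metalated at the carbon next to sulfur | [K+].O=S(=O)([CH-]Cc1ccc(OCc2ccccc2)cc1)c1nnnn1-c1ccccc1 | intermediate
16 | 4-(allyloxy)-2-(benzyloxy)-1-{(E)-3-[4-(benzyloxy)phenyl]prop-1-en-1-yl}benzene | C=CCOc1ccc(/C=C/Cc2ccc(OCc3ccccc3)cc2)c(OCc2ccccc2)c1 | intermediate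
17 | (E)-3-(benzyloxy)-4-{3-[4-(benzyloxy)phenyl]prop-1-en-1-yl}phenol | Oc1ccc(/C=C/Cc2ccc(OCc3ccccc3)cc2)c(OCc2ccccc2)c1 | intermediate
18 | bis(quinone methide): N-acyl oxazolidinone of 3-[4-(benzyloxy)benzyl]-4-[2-(benzyloxy)-4-oxocyclohexa-2,5-dien-1-ylidene]-2-[(4-oxocyclohexa-2,5-dien-1-ylidene)methyl]butanoic acid, with C3 and C4 (oxolane numbering) configured as in 20 | O=C(N1[C@@H](Cc2ccccc2)COC1=O)[C@H](C=C1C=CC(=O)C=C1)[C@H](Cc1ccc(OCc2ccccc2)cc1)C=C1C=CC(=O)C=C1OCc1ccccc1 | intermediate
19 | C5-hydroxy quinone methide: water adduct of 18 at C5, with C3, C4 and C5 configured as in 20 | O=C(N1[C@@H](Cc2ccccc2)COC1=O)[C@H](C=C1C=CC(=O)C=C1)[C@H](Cc1ccc(OCc2ccccc2)cc1)[C@@H](O)c1ccc(O)cc1OCc1ccccc1 | intermediate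
20 | (4S)-4-benzyl-3-{[(2S,3S,4S,5R)-5-[2-(benzyloxy)-4-hydroxyphenyl]-4-[4-(benzyloxy)benzyl]-2-(4-hydroxyphenyl)oxolan-3-yl]carbonyl}oxazolidin-2-one | O=C(N1[C@@H](Cc2ccccc2)COC1=O)[C@H]1[C@H](Cc2ccc(OCc3ccccc3)cc2)[C@H](c2ccc(O)cc2OCc2ccccc2)O[C@@H]1c1ccc(O)cc1 | intermediate
21 | (4S)-4-benzyl-3-{[(2S,3S,4S,5R)-4-[4-(benzyloxy)benzyl]-2-[4-(benzyloxy)phenyl]-5-[2,4-bis(benzyloxy)phenyl]oxolan-3-yl]carbonyl}oxazolidin-2-one | O=C(N1[C@@H](Cc2ccccc2)COC1=O)[C@H]1[C@H](Cc2ccc(OCc3ccccc3)cc2)[C@H](c2ccc(OCc3ccccc3)cc2OCc2ccccc2)O[C@@H]1c1ccc(OCc2ccccc2)cc1 | intermediate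
22 | S-ethyl (2S,3S,4S,5R)-4-[4-(benzyloxy)benzyl]-2-[4-(benzyloxy)phenyl]-5-[2,4-bis(benzyloxy)phenyl]oxolane-3-carbothioate | CCSC(=O)[C@H]1[C@H](Cc2ccc(OCc3ccccc3)cc2)[C@H](c2ccc(OCc3ccccc3)cc2OCc2ccccc2)O[C@@H]1c1ccc(OCc2ccccc2)cc1 | intermediate
23 | 4-bromoresorcinol | Oc1ccc(Br)c(O)c1 | starting material
24 | 2,4-bis(benzyloxy)-1-bromobenzene | Brc1ccc(OCc2ccccc2)cc1OCc1ccccc1 | intermediate
25 | [2,4-bis(benzyloxy)phenyl]lithium | [Li]c1ccc(OCc2ccccc2)cc1OCc1ccccc1 | intermediate
26 | lithium [2,4-bis(benzyloxy)phenyl]triisopropoxyborate | [Li+].CC(C)O[B-](OC(C)C)(OC(C)C)c1ccc(OCc2ccccc2)cc1OCc1ccccc1 | intermediate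
27 | [2,4-bis(benzyloxy)phenyl]boronic acid | OB(O)c1ccc(OCc2ccccc2)cc1OCc1ccccc1 | intermediate
28 | [2,4-bis(benzyloxy)phenyl]{(2S,3S,4S,5R)-4-[4-(benzyloxy)benzyl]-2-[4-(benzyloxy)phenyl]-5-[2,4-bis(benzyloxy)phenyl]oxolan-3-yl}methanone | O=C(c1ccc(OCc2ccccc2)cc1OCc1ccccc1)[C@H]1[C@H](Cc2ccc(OCc3ccccc3)cc2)[C@H](c2ccc(OCc3ccccc3)cc2OCc2ccccc2)O[C@@H]1c1ccc(OCc2ccccc2)cc1 | intermediate
29 | (2,4-dihydroxyphenyl)[(2S,3S,4S,5R)-5-(2,4-dihydroxyphenyl)-4-(4-hydroxybenzyl)-2-(4-hydroxyphenyl)oxolan-3-yl]methanone | O=C(c1ccc(O)cc1O)[C@H]1[C@H](Cc2ccc(O)cc2)[C@H](c2ccc(O)cc2O)O[C@@H]1c1ccc(O)cc1 | target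

## Step count and risks

Total step count: 17.
Longest linear sequence: 10 steps (steps 4, 5, 6, 9, 10, 11, 12, 13, 16, 17).

**First risk, step 11.** Several processes can divert the step:
- Each radical may pair with its own kind.
- Bonding may go through a ring carbon ortho to oxygen, or through the phenoxyl oxygen, instead of through the two side-chain carbons.
- The acyl-bearing methide may lose H3 and rearomatise before water arrives, which stops ring closure.
- Water may add at C2 first, after which closure at C5 leads into the 4,5-trans series.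
- Water may strip magnesium from the imide and weaken the facial bias.

**Second risk, step 16.** Transmetalation to a hindered secondary acyl–palladium species may be slower than protodeboronation of the electron-rich ortho-alkoxy boronic acid, and decarbonylation may intervene.

The fallback replaces the cross-coupling by carbonyl addition. It sets out from 22 and comes back at 28.
- i-Bu2AlH (CH2Cl2, −78 °C) reduces the thioester to the oxolane-3-carbaldehyde F1.
- Aryllithium 25 (from 24 and n-BuLi) adds at −78 °C to give the secondary carbinol F2. This is a mixture at the carbinol carbon, which is of no consequence.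
- Dess–Martin periodinane oxidises F2 to 28.

**Third risk, step 17.** The exposure needed to cleave six ethers may start reductive opening of the oxolane at C5–O1, which is activated by two oxygen donors once the para phenols are free. Acid traces on the catalyst may also ionise this bond and epimerise C5.

The fallback changes to an orthogonal two-stage deprotection. It sets out from 20 and ends at 29.
- TBSCl/imidazole (DMF, rt) gives the bis(silyl ether) imide F3.
- EtSH/n-BuLi gives the bis(silyl ether) thioester F4.
- Liebeskind–Srogl coupling with 27 under the conditions of step 16 gives the tetrabenzyl bis(silyl ether) ketone F5.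
- Hydrogenolysis (H2, Pd(OH)2/C, THF–EtOAc) then has only four ethers to cleave. Both para oxygens that activate C2–O1 and C5–O1 stay silylated during this step, and the product is the bis(silyl ether) tetraphenol F6.
- Bu4NF/AcOH (THF, 0 °C) gives 29.

## Further compounds

F1 | step 16 | (2S,3S,4S,5R)-4-[4-(benzyloxy)benzyl]-2-[4-(benzyloxy)phenyl]-5-[2,4-bis(benzyloxy)phenyl]oxolane-3-carbaldehyde | O=C[C@H]1[C@H](Cc2ccc(OCc3ccccc3)cc2)[C@H](c2ccc(OCc3ccccc3)cc2OCc2ccccc2)O[C@@H]1c1ccc(OCc2ccccc2)cc1
F2 | step 16 | secondary carbinol corresponding to ketone 28, ring configured as in 28, both carbinol epimers | OC(c1ccc(OCc2ccccc2)cc1OCc1ccccc1)[C@H]1[C@H](Cc2ccc(OCc3ccccc3)cc2)[C@H](c2ccc(OCc3ccccc3)cc2OCc2ccccc2)O[C@@H]1c1ccc(OCc2ccccc2)cc1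
F3 | step 17 | bis(tert-butyldimethylsilyl) ether of 20 | O=C(N1[C@@H](Cc2ccccc2)COC1=O)[C@H]1[C@H](Cc2ccc(OCc3ccccc3)cc2)[C@H](c2ccc(O[Si](C)(C)C(C)(C)C)cc2OCc2ccccc2)O[C@@H]1c1ccc(O[Si](C)(C)C(C)(C)C)cc1
F4 | step 17 | S-ethyl (2S,3S,4S,5R)-5-[2-(benzyloxy)-4-(tert-butyldimethylsilyloxy)phenyl]-4-[4-(benzyloxy)benzyl]-2-[4-(tert-butyldimethylsilyloxy)phenyl]oxolane-3-carbothioate | CCSC(=O)[C@H]1[C@H](Cc2ccc(OCc3ccccc3)cc2)[C@H](c2ccc(O[Si](C)(C)C(C)(C)C)cc2OCc2ccccc2)O[C@@H]1c1ccc(O[Si](C)(C)C(C)(C)C)cc1
F5 | step 17 | [2,4-bis(benzyloxy)phenyl]{(2S,3S,4S,5R)-5-[2-(benzyloxy)-4-(tert-butyldimethylsilyloxy)phenyl]-4-[4-(benzyloxy)benzyl]-2-[4-(tert-butyldimethylsilyloxy)phenyl]oxolan-3-yl}methanone | O=C(c1ccc(OCc2ccccc2)cc1OCc1ccccc1)[C@H]1[C@H](Cc2ccc(OCc3ccccc3)cc2)[C@H](c2ccc(O[Si](C)(C)C(C)(C)C)cc2OCc2ccccc2)O[C@@H]1c1ccc(O[Si](C)(C)C(C)(C)C)cc1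
F6 | step 17 | (2,4-dihydroxyphenyl){(2S,3S,4S,5R)-5-[4-(tert-butyldimethylsilyloxy)-2-hydroxyphenyl]-4-(4-hydroxybenzyl)-2-[4-(tert-butyldimethylsilyloxy)phenyl]oxolan-3-yl}methanone | O=C(c1ccc(O)cc1O)[C@H]1[C@H](Cc2ccc(O)cc2)[C@H](c2ccc(O[Si](C)(C)C(C)(C)C)cc2O)O[C@@H]1c1ccc(O[Si](C)(C)C(C)(C)C)cc1
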